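**Retrosynthetic overview**

1. Locants: ring C1 (bears the side chain), C2 (vinylic methyl), C3–C5 (CH2), C6 (CMe2); side chain C1'–C10' counted from the ring (C10' = carbinol). The last C–C bond is C6'–C7', made by Negishi coupling of a homoallylic zinc reagent (ring + C1'–C6') with an (E)-alkenyl bromide (C7'–C10' + butenolide), followed by global desilylation.
2. Alkenyl bromide: a bromo-phosphonate olefination of an (R)-β-silyloxy aldehyde fixes the C7'=C8' geometry. The (R)-carbinol comes from asymmetric hydrogenation of a 3-furyl β-keto ester. The butenolide is unmasked from the furan (singlet oxygen, then NaBH4) before the fragments meet.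
3. Cyclohexene: C2–C5 come from cyclobutanone and C1/C6 from a silyl alkyne that already carries C1'–C6'. Nickel-catalysed insertion of the alkyne into the C(=O)–CH2 bond forms C1–C2 and C5–C6 in one operation. The three methyl groups follow by Si→Me exchange, conjugate methylation/enol triflation and methyl cross-coupling.
4. Enabling feature: the tetrasubstituted C1=C2 olefin is flanked by three contiguous ring CH2 groups (C3–C5) and by C6. C2–C5 therefore map onto the strained four-membered ring of cyclobutanone (C2 = its carbonyl carbon), and C1/C6 onto an alkyne whose C6 terminus carries silicon as a removable regiocontrol group.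
5. Ring order: the six-membered carbocycle first (step 5), the butenolide second (step 18, on the other fragment).

Key step: step 5

Remark: compounds 1, 5, 8, 20 and 24 are taken as commercial; the nickelacycles 9 and 10 are drawn without the phosphine on nickel; 13 is a transient diastereomer mixture whose stereocentres vanish within step 6.

**Route**

Step 1
Reactants: 1 4-methylpent-3-en-1-ol
Product: 2 tert-butyldimethyl[(4-methylpent-3-en-1-yl)oxy]silane
Conditions: TBSCl, imidazole, DMF, rt
Reagents that add atoms: tert-butyldimethylsilyl chloride, CC(C)(C)[Si](C)(C)Cl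
Why: Standard silylation of a primary alcohol gives a protecting group that survives organolithium, nickel, cuprate and Grignard steps.

Step 2
Reactants: 2 tert-butyldimethyl[(4-methylpent-3-en-1-yl)oxy]silane
Product: 3 (2E)-5-[(tert-butyldimethylsilyl)oxy]-2-methylpent-2-en-1-ol
Conditions: SeO2 (cat.), t-BuOOH, salicylic acid (cat.), CH2Cl2, rt
Reagents that add atoms: tert-butyl hydroperoxide, CC(C)(C)OO
Why: SeO2-catalysed allylic oxidation (Riley type; ene reaction then [2,3]-shift) attacks the (E)-methyl group of a gem-dimethyl trisubstituted olefin, which fixes the E geometry of the future C3'=C4' bond.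

Step 3
Reactants: 3 (2E)-5-[(tert-butyldimethylsilyl)oxy]-2-methylpent-2-en-1-ol
Product: 4 {[(3E)-5-bromo-4-methylpent-3-en-1-yl]oxy}(tert-butyl)dimethylsilane
Conditions: CBr4, PPh3, CH2Cl2, 0 °C
Reagents that add atoms: carbon tetrabromide, BrC(Br)(Br)Br
Why: Appel bromination of a primary allylic alcohol should proceed at low temperature without allylic transposition and without touching the silyl ether or the olefin geometry.

Step 4
Reactants: 4 {[(3E)-5-bromo-4-methylpent-3-en-1-yl]oxy}(tert-butyl)dimethylsilane; 5 1-(trimethylsilyl)propyne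
Product: 7 tert-butyldimethyl{[(3E)-4-methyl-8-(trimethylsilyl)oct-3-en-7-yn-1-yl]oxy}silane, via lithiated silylpropyne 6 (not isolated)
Conditions: n-BuLi, THF, −78 °C; then 4, −78 °C → rt
Reagents that add atoms: none
Why: Propargylic lithiation of the silylpropyne and SN2 alkylation by the primary allylic bromide give the 1,5-enyne; the silyl group keeps the nucleophile propargylic and becomes the regiocontrol element of step 5.

Step 5
Reactants: 7 tert-butyldimethyl{[(3E)-4-methyl-8-(trimethylsilyl)oct-3-en-7-yn-1-yl]oxy}silane; 8 cyclobutanone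
Product: 11 2-[(3E)-6-[(tert-butyldimethylsilyl)oxy]-3-methylhex-3-en-1-yl]-3-(trimethylsilyl)cyclohex-2-en-1-one, via oxanickelacyclopentene 9 (not isolated), via nickelacycloheptenone 10 (not isolated)
Conditions: Ni(cod)2 (10 mol %), PCy3 (20 mol %), cyclobutanone (3 equiv), toluene, 100 °C, sealed tube
Reagents that add atoms: none
Why: Zerovalent nickel joins the alkyne and the ketone carbonyl by oxidative cyclisation to the spiro oxanickelacyclopentene 9 (forming C1–C2), β-carbon elimination then opens the four-membered ring with release of its strain to give the seven-membered nickelacycle 10, and C(sp2)–C(sp3) reductive elimination forms C5–C6 and returns zerovalent nickel. The closest known reaction type is the nickel-catalysed intermolecular insertion of internal alkynes into cyclobutanones (a formal [4+2] by C–C cleavage), applied here to the parent ketone and a C-silyl alkyne. The six-membered ring is closed by that reductive elimination, that is, a two-carbon ring expansion of the cyclobutanone and not an ionic or radical exo/endo closure. No stereocentre is created. The step needs regioselectivity, with the carbonyl carbon bonding to the chain-bearing alkyne carbon and the ring CH2 to the other one; the trimethylsilyl group should secure this because the silicon-bearing carbon prefers the position on nickel (α-silyl stabilisation of the C–Ni bond, large group remote from the forming C–C bond), and it also suppresses alkyne oligomerisation. The trisubstituted olefin and the silyl ether should not engage zerovalent nickel, and the bulky donor phosphine is chosen so that reductive elimination from 10 outruns β-hydride elimination.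

Step 6
Reactants: 11 2-[(3E)-6-[(tert-butyldimethylsilyl)oxy]-3-methylhex-3-en-1-yl]-3-(trimethylsilyl)cyclohex-2-en-1-one
Product: 14 2-[(3E)-6-[(tert-butyldimethylsilyl)oxy]-3-methylhex-3-en-1-yl]-3-methylcyclohex-2-en-1-one, via lithium enolate 12 (not isolated), via bromo silyl ketone 13 (not isolated)
Conditions: Me2CuLi (from MeLi, CuI), Et2O, −78 → 0 °C; then NBS, THF, −78 °C → rt
Reagents that add atoms: lithium dimethylcuprate, [Li+].C[Cu-]C
Why: Cuprate conjugate addition to the β-silyl enone and α-bromination of the enolate give a β-silyl α-bromo ketone that should lose Me3SiBr by anti elimination (desilylbromination, silicon as a masked double bond), so silicon is replaced by methyl and the enone is restored; the transient stereocentres are destroyed again.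

Step 7
Reactants: 14 2-[(3E)-6-[(tert-butyldimethylsilyl)oxy]-3-methylhex-3-en-1-yl]-3-methylcyclohex-2-en-1-one
Product: 16 2-[(3E)-6-[(tert-butyldimethylsilyl)oxy]-3-methylhex-3-en-1-yl]-3,3-dimethylcyclohex-1-en-1-yl trifluoromethanesulfonate, via lithium enolate 15 (not isolated)
Conditions: Me2CuLi (from MeLi, CuI), Et2O, 0 °C; then PhNTf2, THF, 0 °C → rt
Reagents that add atoms: lithium dimethylcuprate, [Li+].C[Cu-]C; N-phenylbis(trifluoromethanesulfonimide), O=S(=O)(N(c1ccccc1)S(=O)(=O)C(F)(F)F)C(F)(F)F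
Why: A second cuprate conjugate addition builds the gem-dimethyl carbon C6, and O-triflation of the regiodefined enolate (McMurry–Scott type) fixes the position of the future C1=C2 olefin.

Step 8
Reactants: 16 2-[(3E)-6-[(tert-butyldimethylsilyl)oxy]-3-methylhex-3-en-1-yl]-3,3-dimethylcyclohex-1-en-1-yl trifluoromethanesulfonate
Product: 17 tert-butyldimethyl{[(3E)-4-methyl-6-(2,6,6-trimethylcyclohex-1-en-1-yl)hex-3-en-1-yl]oxy}silane
Conditions: MeMgBr, Fe(acac)3 (5 mol %), THF–NMP, −30 → 0 °C
Reagents that add atoms: methylmagnesium bromide, C[Mg]Br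
Why: Iron-catalysed Kumada-type cross-coupling of the alkenyl triflate with MeMgBr should install the vinylic methyl group without moving the double bond and without touching the silyl ether or the chain olefin.

Step 9
Reactants: 17 tert-butyldimethyl{[(3E)-4-methyl-6-(2,6,6-trimethylcyclohex-1-en-1-yl)hex-3-en-1-yl]oxy}silane
Product: 18 (3E)-4-methyl-6-(2,6,6-trimethylcyclohex-1-en-1-yl)hex-3-en-1-ol
Conditions: Bu4NF, THF, 0 °C → rt
Reagents that add atoms: none
Why: Fluoride cleavage of the primary silyl ether is routine and leaves both olefins untouched.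

Step 10
Reactants: 18 (3E)-4-methyl-6-(2,6,6-trimethylcyclohex-1-en-1-yl)hex-3-en-1-ol
Product: 19 2-[(3E)-6-iodo-3-methylhex-3-en-1-yl]-1,3,3-trimethylcyclohex-1-ene
Conditions: I2, PPh3, imidazole, CH2Cl2, 0 °C
Reagents that add atoms: iodine, II
Why: Appel-type iodination (Garegg–Samuelsson conditions) converts the primary alcohol by SN2 displacement under buffered conditions that should spare the tri- and tetrasubstituted olefins.

Step 11
Reactants: 20 ethyl 3-(furan-3-yl)-3-oxopropanoate
Product: 21 ethyl (3R)-3-(furan-3-yl)-3-hydroxypropanoate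
Conditions: H2 (10 atm), RuCl2[(S)-BINAP] (0.5 mol %), EtOH, 50 °C
Reagents that add atoms: none
Why: Noyori asymmetric hydrogenation of a β-keto ester: chelation of the keto ester to the (S)-BINAP ruthenium hydride exposes one carbonyl face and should set the (R)-carbinol (the sense known for aryl β-keto esters); the furan is not reduced under these homogeneous conditions.

Step 12
Reactants: 21 ethyl (3R)-3-(furan-3-yl)-3-hydroxypropanoate
Product: 22 ethyl (3R)-3-[(tert-butyldimethylsilyl)oxy]-3-(furan-3-yl)propanoate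
Conditions: TBSCl, imidazole, DMF, rt
Reagents that add atoms: tert-butyldimethylsilyl chloride, CC(C)(C)[Si](C)(C)Cl
Why: Silylation of the secondary alcohol occurs at oxygen and does not touch the stereocentre.

Step 13
Reactants: 22 ethyl (3R)-3-[(tert-butyldimethylsilyl)oxy]-3-(furan-3-yl)propanoate
Product: 23 (3R)-3-[(tert-butyldimethylsilyl)oxy]-3-(furan-3-yl)propanal
Conditions: i-Bu2AlH (1.1 equiv), CH2Cl2, −78 °C; aqueous tartrate work-up
Reagents that add atoms: none
Why: Partial ester reduction with i-Bu2AlH at low temperature should stop at the aldehyde through the stable tetrahedral aluminium hemiacetal; the β-silyloxy stereocentre is not epimerisable.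

Step 14
Reactants: 24 methyl 2-[bis(2,2,2-trifluoroethoxy)phosphoryl]acetate
Product: 26 methyl 2-bromo-2-[bis(2,2,2-trifluoroethoxy)phosphoryl]acetate, via dibromo phosphonoacetate 25 (not isolated)
Conditions: Br2, aq. NaOH, 0 °C; then Na2SO3, H2O–EtOH, 0 °C
Reagents that add atoms: bromine, BrBr
Why: Exhaustive hypobromite bromination of the active methylene followed by selective sulfite reduction of one C–Br bond (the established route to α-halo phosphonoacetates) should give the monobromo reagent cleanly, which direct monobromination would not.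

Step 15
Reactants: 26 methyl 2-bromo-2-[bis(2,2,2-trifluoroethoxy)phosphoryl]acetate; 23 (3R)-3-[(tert-butyldimethylsilyl)oxy]-3-(furan-3-yl)propanal
Product: 28 methyl (2E,5R)-2-bromo-5-[(tert-butyldimethylsilyl)oxy]-5-(furan-3-yl)pent-2-enoate, via potassium phosphonate carbanion 27 (not isolated)
Conditions: KOt-Bu, 18-crown-6, THF, −78 °C; then 23
Reagents that add atoms: none
Why: Still–Gennari-type Horner–Wadsworth–Emmons olefination: the electron-poor bis(trifluoroethyl) phosphonate eliminates from the kinetic adduct, so the ester should end up cis to the new alkyl group and bromine trans to it ((E)-α-bromo enoate); the stereocentre is untouched.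

Step 16
Reactants: 28 methyl (2E,5R)-2-bromo-5-[(tert-butyldimethylsilyl)oxy]-5-(furan-3-yl)pent-2-enoate
Product: 29 (2E,5R)-2-bromo-5-[(tert-butyldimethylsilyl)oxy]-5-(furan-3-yl)pent-2-en-1-ol
Conditions: i-Bu2AlH (2.2 equiv), CH2Cl2, −78 °C
Reagents that add atoms: none
Why: 1,2-Reduction of the enoate with i-Bu2AlH gives the allylic alcohol; alkenyl bromide, furan and silyl ether are inert and the olefin geometry is retained.

Step 17
Reactants: 29 (2E,5R)-2-bromo-5-[(tert-butyldimethylsilyl)oxy]-5-(furan-3-yl)pent-2-en-1-ol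
Product: 30 3-[(1R,3E)-4-bromo-1,5-bis[(tert-butyldimethylsilyl)oxy]pent-3-en-1-yl]furan
Conditions: TBSCl, imidazole, DMF, rt
Reagents that add atoms: tert-butyldimethylsilyl chloride, CC(C)(C)[Si](C)(C)Cl
Why: Silylation of the primary allylic alcohol removes the only acidic proton before the organozinc coupling.

Step 18
Reactants: 30 3-[(1R,3E)-4-bromo-1,5-bis[(tert-butyldimethylsilyl)oxy]pent-3-en-1-yl]furan
Product: 33 4-[(1R,3E)-4-bromo-1,5-bis[(tert-butyldimethylsilyl)oxy]pent-3-en-1-yl]furan-2(5H)-one, via furan endoperoxide 31 (not isolated), via hydroxybutenolide 32 (not isolated)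
Conditions: O2, hν (visible), rose bengal (cat.), i-Pr2NEt, CH2Cl2, −78 °C; then NaBH4, EtOH, 0 °C; acidify to pH 3
Reagents that add atoms: dioxygen, O=O
Why: Singlet oxygen adds [4+2] to the furan (the only electron-rich π-system here), the hindered base removes the bridgehead proton remote from the bulky side chain (Kornblum–DeLaMare fragmentation) so that the lactol carbon lies next to the substituent, and NaBH4 reduction of this masked aldehyde followed by lactonisation should give the 4-substituted butenolide; the carbinol stereocentre is not involved.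

Step 19
Reactants: 19 2-[(3E)-6-iodo-3-methylhex-3-en-1-yl]-1,3,3-trimethylcyclohex-1-ene; 33 4-[(1R,3E)-4-bromo-1,5-bis[(tert-butyldimethylsilyl)oxy]pent-3-en-1-yl]furan-2(5H)-one
Product: 35 4-[(1R,3Z,7E)-1-[(tert-butyldimethylsilyl)oxy]-4-{[(tert-butyldimethylsilyl)oxy]methyl}-8-methyl-10-(2,6,6-trimethylcyclohex-1-en-1-yl)deca-3,7-dien-1-yl]furan-2(5H)-one, via alkylzinc iodide 34 (not isolated)
Conditions: Zn, LiCl, THF, 40 °C; then 33, Pd(dppf)Cl2 (5 mol %), THF–NMP, 50 °C
Reagents that add atoms: none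
Why: LiCl-assisted zinc insertion into the primary iodide and Negishi sp3–sp2 coupling with the alkenyl bromide should proceed with retention of olefin geometry, which sets the (3Z) olefin; the organozinc is mild enough for the butenolide and the silyl ethers.

Step 20
Reactants: 35 4-[(1R,3Z,7E)-1-[(tert-butyldimethylsilyl)oxy]-4-{[(tert-butyldimethylsilyl)oxy]methyl}-8-methyl-10-(2,6,6-trimethylcyclohex-1-en-1-yl)deca-3,7-dien-1-yl]furan-2(5H)-one
Product: 36 4-[(1R,3Z,7E)-1-hydroxy-4-(hydroxymethyl)-8-methyl-10-(2,6,6-trimethylcyclohex-1-en-1-yl)deca-3,7-dien-1-yl]furan-2(5H)-one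
Conditions: HF·pyridine, pyridine, THF, 0 °C → rt
Reagents that add atoms: none
Why: Buffered acidic fluoride should remove both silyl ethers without opening or isomerising the butenolide and without touching the stereocentre or the olefins.

**Compound list**

1 | 4-methylpent-3-en-1-ol | CC(C)=CCCO | starting material
2 | tert-butyldimethyl[(4-methylpent-3-en-1-yl)oxy]silane | CC(C)=CCCO[Si](C)(C)C(C)(C)C | intermediate
3 | (2E)-5-[(tert-butyldimethylsilyl)oxy]-2-methylpent-2-en-1-ol | OC/C(C)=C/CCO[Si](C)(C)C(C)(C)C | intermediate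
4 | {[(3E)-5-bromo-4-methylpent-3-en-1-yl]oxy}(tert-butyl)dimethylsilane | BrC/C(C)=C/CCO[Si](C)(C)C(C)(C)C | intermediate
5 | 1-(trimethylsilyl)propyne | CC#C[Si](C)(C)C | starting material
6 | 3-lithio-1-(trimethylsilyl)propyne | [Li]CC#C[Si](C)(C)C | intermediate (not isolated)
7 | tert-butyldimethyl{[(3E)-4-methyl-8-(trimethylsilyl)oct-3-en-7-yn-1-yl]oxy}silane | C[Si](C)(C)C#CCC/C(C)=C/CCO[Si](C)(C)C(C)(C)C | intermediate
8 | cyclobutanone | O=C1CCC1 | starting material
9 | spiro oxanickelacyclopentene from 7 and 8 (phosphine on nickel omitted) | C[Si](C)(C)C1=C(CC/C(C)=C/CCO[Si](C)(C)C(C)(C)C)C2(CCC2)O[Ni]1 | intermediate (not isolated)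
10 | seven-membered nickelacycloheptenone (phosphine on nickel omitted) | C[Si](C)(C)C1=C(CC/C(C)=C/CCO[Si](C)(C)C(C)(C)C)C(=O)CCC[Ni]1 | intermediate (not isolated)
11 | 2-[(3E)-6-[(tert-butyldimethylsilyl)oxy]-3-methylhex-3-en-1-yl]-3-(trimethylsilyl)cyclohex-2-en-1-one | C[Si](C)(C)C1=C(CC/C(C)=C/CCO[Si](C)(C)C(C)(C)C)C(=O)CCC1 | intermediate
12 | lithium enolate of 2-[(3E)-6-(silyloxy)-3-methylhex-3-en-1-yl]-3-methyl-3-(trimethylsilyl)cyclohexanone | [Li]OC1=C(CC/C(C)=C/CCO[Si](C)(C)C(C)(C)C)C(C)([Si](C)(C)C)CCC1 | intermediate (not isolated)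
13 | 2-bromo-2-[(3E)-6-[(tert-butyldimethylsilyl)oxy]-3-methylhex-3-en-1-yl]-3-methyl-3-(trimethylsilyl)cyclohexanone (diastereomer mixture) | O=C1CCCC(C)([Si](C)(C)C)C1(Br)CC/C(C)=C/CCO[Si](C)(C)C(C)(C)C | intermediate (not isolated)
14 | 2-[(3E)-6-[(tert-butyldimethylsilyl)oxy]-3-methylhex-3-en-1-yl]-3-methylcyclohex-2-en-1-one | O=C1CCCC(C)=C1CC/C(C)=C/CCO[Si](C)(C)C(C)(C)C | intermediate
15 | lithium 2-[(3E)-6-[(tert-butyldimethylsilyl)oxy]-3-methylhex-3-en-1-yl]-3,3-dimethylcyclohex-1-en-1-olate | [Li]OC1=C(CC/C(C)=C/CCO[Si](C)(C)C(C)(C)C)C(C)(C)CCC1 | intermediate (not isolated)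
16 | 2-[(3E)-6-[(tert-butyldimethylsilyl)oxy]-3-methylhex-3-en-1-yl]-3,3-dimethylcyclohex-1-en-1-yl trifluoromethanesulfonate | O=S(=O)(OC1=C(CC/C(C)=C/CCO[Si](C)(C)C(C)(C)C)C(C)(C)CCC1)C(F)(F)F | intermediate
17 | tert-butyldimethyl{[(3E)-4-methyl-6-(2,6,6-trimethylcyclohex-1-en-1-yl)hex-3-en-1-yl]oxy}silane | CC1=C(CC/C(C)=C/CCO[Si](C)(C)C(C)(C)C)C(C)(C)CCC1 | intermediate
18 | (3E)-4-methyl-6-(2,6,6-trimethylcyclohex-1-en-1-yl)hex-3-en-1-ol | CC1=C(CC/C(C)=C/CCO)C(C)(C)CCC1 | intermediate
19 | 2-[(3E)-6-iodo-3-methylhex-3-en-1-yl]-1,3,3-trimethylcyclohex-1-ene | CC1=C(CC/C(C)=C/CCI)C(C)(C)CCC1 | intermediate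
20 | ethyl 3-(furan-3-yl)-3-oxopropanoate | CCOC(=O)CC(=O)c1ccoc1 | starting material
21 | ethyl (3R)-3-(furan-3-yl)-3-hydroxypropanoate | CCOC(=O)C[C@@H](O)c1ccoc1 | intermediate
22 | ethyl (3R)-3-[(tert-butyldimethylsilyl)oxy]-3-(furan-3-yl)propanoate | CCOC(=O)C[C@@H](O[Si](C)(C)C(C)(C)C)c1ccoc1 | intermediate
23 | (3R)-3-[(tert-butyldimethylsilyl)oxy]-3-(furan-3-yl)propanal | O=CC[C@@H](O[Si](C)(C)C(C)(C)C)c1ccoc1 | intermediate
24 | methyl 2-[bis(2,2,2-trifluoroethoxy)phosphoryl]acetate | COC(=O)CP(=O)(OCC(F)(F)F)OCC(F)(F)F | starting material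
25 | methyl 2,2-dibromo-2-[bis(2,2,2-trifluoroethoxy)phosphoryl]acetate | COC(=O)C(Br)(Br)P(=O)(OCC(F)(F)F)OCC(F)(F)F | intermediate (not isolated)
26 | methyl 2-bromo-2-[bis(2,2,2-trifluoroethoxy)phosphoryl]acetate | COC(=O)C(Br)P(=O)(OCC(F)(F)F)OCC(F)(F)F | intermediate
27 | potassium salt of the carbanion of 26 | [K+].COC(=O)[C-](Br)P(=O)(OCC(F)(F)F)OCC(F)(F)F | intermediate (not isolated)
28 | methyl (2E,5R)-2-bromo-5-[(tert-butyldimethylsilyl)oxy]-5-(furan-3-yl)pent-2-enoate | COC(=O)/C(Br)=C\C[C@@H](O[Si](C)(C)C(C)(C)C)c1ccoc1 | intermediate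
29 | (2E,5R)-2-bromo-5-[(tert-butyldimethylsilyl)oxy]-5-(furan-3-yl)pent-2-en-1-ol | OC/C(Br)=C\C[C@@H](O[Si](C)(C)C(C)(C)C)c1ccoc1 | intermediate
30 | 3-[(1R,3E)-4-bromo-1,5-bis[(tert-butyldimethylsilyl)oxy]pent-3-en-1-yl]furan | CC(C)(C)[Si](C)(C)OC/C(Br)=C\C[C@@H](O[Si](C)(C)C(C)(C)C)c1ccoc1 | intermediate
31 | furan endoperoxide of 30 (2,3,7-trioxabicyclo[2.2.1]hept-5-ene, side chain on C5) | CC(C)(C)[Si](C)(C)OC/C(Br)=C\C[C@@H](O[Si](C)(C)C(C)(C)C)C1=CC2OOC1O2 | intermediate (not isolated)
32 | 4-[(1R,3E)-4-bromo-1,5-bis[(tert-butyldimethylsilyl)oxy]pent-3-en-1-yl]-5-hydroxyfuran-2(5H)-one (lactol epimers) | CC(C)(C)[Si](C)(C)OC/C(Br)=C\C[C@@H](O[Si](C)(C)C(C)(C)C)C1=CC(=O)OC1O | intermediate (not isolated)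
33 | 4-[(1R,3E)-4-bromo-1,5-bis[(tert-butyldimethylsilyl)oxy]pent-3-en-1-yl]furan-2(5H)-one | CC(C)(C)[Si](C)(C)OC/C(Br)=C\C[C@@H](O[Si](C)(C)C(C)(C)C)C1=CC(=O)OC1 | intermediate
34 | [(3E)-4-methyl-6-(2,6,6-trimethylcyclohex-1-en-1-yl)hex-3-en-1-yl]zinc iodide | CC1=C(CC/C(C)=C/CC[Zn]I)C(C)(C)CCC1 | intermediate (not isolated)
35 | 4-[(1R,3Z,7E)-1-[(tert-butyldimethylsilyl)oxy]-4-{[(tert-butyldimethylsilyl)oxy]methyl}-8-methyl-10-(2,6,6-trimethylcyclohex-1-en-1-yl)deca-3,7-dien-1-yl]furan-2(5H)-one | CC1=C(CC/C(C)=C/CC/C(=C/C[C@@H](O[Si](C)(C)C(C)(C)C)C2=CC(=O)OC2)CO[Si](C)(C)C(C)(C)C)C(C)(C)CCC1 | intermediate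
36 | 4-[(1R,3Z,7E)-1-hydroxy-4-(hydroxymethyl)-8-methyl-10-(2,6,6-trimethylcyclohex-1-en-1-yl)deca-3,7-dien-1-yl]furan-2(5H)-one | CC1=C(CC/C(C)=C/CC/C(=C/C[C@@H](O)C2=CC(=O)OC2)CO)C(C)(C)CCC1 | target

**Step count and risks**

Total step count: 20. Longest linear sequence: 12 steps (steps 1–10, 19, 20, from 4-methylpent-3-en-1-ol).

Steps most likely to fail:

1. Step 5 (key step). The seven-membered nickelacycle may undergo β-hydride elimination at the unsubstituted ring CH2 groups instead of reductive elimination, giving ring-opened enone. Oxidative cyclisation of the hindered silyl alkyne with the ketone may also be slow, so that catalyst decomposition or alkyne oligomerisation wins. Fallback (sets out from 3, comes back at 17): oxidation of 3 with MnO2 should give (2E)-5-[(tert-butyldimethylsilyl)oxy]-2-methylpent-2-enal F1. Wittig methylenation (Ph3P=CH2) leads to tert-butyl{[(3E)-4-methylhexa-3,5-dien-1-yl]oxy}dimethylsilane F2. Hydroboration of its terminal vinyl group with 9-BBN-H gives 9-[(3E)-6-[(tert-butyldimethylsilyl)oxy]-3-methylhex-3-en-1-yl]-9-borabicyclo[3.3.1]nonane F3. B-alkyl Suzuki–Miyaura coupling (Pd(dppf)Cl2, AsPh3, Cs2CO3, DMF–THF–H2O) with 2,6,6-trimethylcyclohex-1-en-1-yl trifluoromethanesulfonate F4, made from commercial 2,2,6-trimethylcyclohexanone with LiN(i-Pr)2 and PhNTf2, would give 17 and bypass steps 4–8.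

2. Step 6. Conjugate addition at the fully substituted, silicon-bearing β-carbon may be slow, so that 1,2-addition or simple enolisation competes. The bromo silyl ketone may also fail to adopt the anti arrangement needed for clean loss of Me3SiBr. Fallback (sets out from 11, comes back at 16): Luche reduction (NaBH4, CeCl3·7H2O, MeOH) to 2-[(3E)-6-[(tert-butyldimethylsilyl)oxy]-3-methylhex-3-en-1-yl]-3-(trimethylsilyl)cyclohex-2-en-1-ol F5 makes the vinylsilane electron-rich. Ipso-iododesilylation (NIS, (CF3)2CHOH, 0 °C) then gives 2-[(3E)-6-[(tert-butyldimethylsilyl)oxy]-3-methylhex-3-en-1-yl]-3-iodocyclohex-2-en-1-ol F6. Dess–Martin oxidation gives 2-[(3E)-6-[(tert-butyldimethylsilyl)oxy]-3-methylhex-3-en-1-yl]-3-iodocyclohex-2-en-1-one F7. Excess Me2CuLi (addition–elimination to 14, then conjugate addition to 15, both in the flask) followed by PhNTf2 would deliver 16.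

3. Step 19. Oxidative addition at the hindered trisubstituted alkenyl bromide may be slow, which leaves the alkylzinc open to protonation or β-hydride loss; prolonged heating may isomerise or open the butenolide. Fallback (sets out from 19, with 24 and 23, comes back at 36): alkylation of 24 with 19 (NaH, DMF) should give methyl (5E)-2-[bis(2,2,2-trifluoroethoxy)phosphoryl]-6-methyl-8-(2,6,6-trimethylcyclohex-1-en-1-yl)oct-5-enoate F8. Still–Gennari olefination with 23 (KN(SiMe3)2, 18-crown-6, THF, −78 °C) gives methyl (2Z,5R)-5-[(tert-butyldimethylsilyl)oxy]-5-(furan-3-yl)-2-[(3E)-4-methyl-6-(2,6,6-trimethylcyclohex-1-en-1-yl)hex-3-en-1-yl]pent-2-enoate F9. Reduction with i-Bu2AlH gives the corresponding (2Z)-allylic alcohol F10. Photooxygenation (O2, hν, rose bengal, i-Pr2NEt, −78 °C) and NaBH4 reduction give 4-[(1R,3Z,7E)-1-[(tert-butyldimethylsilyl)oxy]-4-(hydroxymethyl)-8-methyl-10-(2,6,6-trimethylcyclohex-1-en-1-yl)deca-3,7-dien-1-yl]furan-2(5H)-one F11. HF·pyridine would then give 36.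

Further compounds
F1 | step 5 | (2E)-5-[(tert-butyldimethylsilyl)oxy]-2-methylpent-2-enal | O=C/C(C)=C/CCO[Si](C)(C)C(C)(C)C
F2 | step 5 | tert-butyl{[(3E)-4-methylhexa-3,5-dien-1-yl]oxy}dimethylsilane | C=C/C(C)=C/CCO[Si](C)(C)C(C)(C)C
F3 | step 5 | 9-[(3E)-6-[(tert-butyldimethylsilyl)oxy]-3-methylhex-3-en-1-yl]-9-borabicyclo[3.3.1]nonane | CC(C)(C)[Si](C)(C)OCC/C=C(\C)CCB1C2CCCC1CCC2
F4 | step 5 | 2,6,6-trimethylcyclohex-1-en-1-yl trifluoromethanesulfonate | CC1=C(OS(=O)(=O)C(F)(F)F)C(C)(C)CCC1
F5 | step 6 | 2-[(3E)-6-[(tert-butyldimethylsilyl)oxy]-3-methylhex-3-en-1-yl]-3-(trimethylsilyl)cyclohex-2-en-1-ol | OC1CCCC([Si](C)(C)C)=C1CC/C(C)=C/CCO[Si](C)(C)C(C)(C)C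
F6 | step 6 | 2-[(3E)-6-[(tert-butyldimethylsilyl)oxy]-3-methylhex-3-en-1-yl]-3-iodocyclohex-2-en-1-ol | OC1CCCC(I)=C1CC/C(C)=C/CCO[Si](C)(C)C(C)(C)C
F7 | step 6 | 2-[(3E)-6-[(tert-butyldimethylsilyl)oxy]-3-methylhex-3-en-1-yl]-3-iodocyclohex-2-en-1-one | O=C1CCCC(I)=C1CC/C(C)=C/CCO[Si](C)(C)C(C)(C)C
F8 | step 19 | methyl (5E)-2-[bis(2,2,2-trifluoroethoxy)phosphoryl]-6-methyl-8-(2,6,6-trimethylcyclohex-1-en-1-yl)oct-5-enoate | COC(=O)C(CC/C=C(\C)CCC1=C(C)CCCC1(C)C)P(=O)(OCC(F)(F)F)OCC(F)(F)F
F9 | step 19 | methyl (2Z,5R)-5-[(tert-butyldimethylsilyl)oxy]-5-(furan-3-yl)-2-[(3E)-4-methyl-6-(2,6,6-trimethylcyclohex-1-en-1-yl)hex-3-en-1-yl]pent-2-enoate | CC1=C(CC/C(C)=C/CC/C(=C/C[C@@H](O[Si](C)(C)C(C)(C)C)c2ccoc2)C(=O)OC)C(C)(C)CCC1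
F10 | step 19 | (2Z,5R)-5-[(tert-butyldimethylsilyl)oxy]-5-(furan-3-yl)-2-[(3E)-4-methyl-6-(2,6,6-trimethylcyclohex-1-en-1-yl)hex-3-en-1-yl]pent-2-en-1-ol | CC1=C(CC/C(C)=C/CC/C(=C/C[C@@H](O[Si](C)(C)C(C)(C)C)c2ccoc2)CO)C(C)(C)CCC1
F11 | step 19 | 4-[(1R,3Z,7E)-1-[(tert-butyldimethylsilyl)oxy]-4-(hydroxymethyl)-8-methyl-10-(2,6,6-trimethylcyclohex-1-en-1-yl)deca-3,7-dien-1-yl]furan-2(5H)-one | CC1=C(CC/C(C)=C/CC/C(=C/C[C@@H](O[Si](C)(C)C(C)(C)C)C2=CC(=O)OC2)CO)C(C)(C)CCC1
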